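**Plan**

- Retrosynthesis: the C3 hydroxyl is removed first (enol ether oxidation). Ring C is then opened at C2–C3 to an aryl diazomethyl ketone whose O1 carries a 4-oxygenated benzyl group. Further cuts are C3–C4 (acyl chloride plus diazomethane), O1–CH2 (Williamson), C4–C4a (ortho-formylation) and C8–CH2–aryl (aryl Grignard on a ring A aldehyde, then hydrogenolysis).
- Enabling feature: C2 is a benzylic CH bound to O1 and stands 1,6 to C3 along C3–C4–C4a–C8a–O1–C2. A carbene at C3 of a C4 ketone on ring A therefore reaches a C–H bond of the O1–CH2–aryl ether, and the pyranone ring C closes by making C2–C3.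
- Forward order: ring A (from 2,6-dihydroxy-4-methoxybenzaldehyde) receives the C8 benzyl group, then the C4 carbon, the O1 benzyl ether and the diazomethyl carbon C3. Ring C is then closed, C3 is hydroxylated and all ethers are cleaved.
- Stereochemistry: C2 is set by the chiral dirhodium carboxylate, which selects one enantiotopic benzylic hydrogen. C3 follows by substrate control, the oxidant adding to the enol ether face opposite the C2 aryl group (2,3-trans, 2R,3R).
- Protecting groups: MOM (methoxymethyl) on O7 and on both para-phenols. O5 stays a methyl ether because its primary C–H bonds resist the carbene, and the chelated ether is cleaved at the end by BCl3.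

Key step: step 11

Assumption: the Rh2(BSP)4 enantiomer that furnishes the (2S)-flavanone is the one used.

**Route**

Step 1
Reactants: 1 2,6-dihydroxy-4-methoxybenzaldehyde
Product: 2 2-hydroxy-4-methoxy-6-(methoxymethoxy)benzaldehyde
Conditions: MOMCl (1.05 equiv), iPr2NEt, CH2Cl2, 0 °C
Reagents that add atoms: chloromethyl methyl ether (MOMCl), COCCl
Why: O-alkylation of a phenol to its MOM acetal: the two hydroxyls of 1 are equivalent, and once one is capped the other is held in a hydrogen bond to the aldehyde and is far less nucleophilic, so about one equivalent of MOMCl should stop at the mono-ether.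

Step 2
Reactants: 3 4-bromophenol
Product: 4 1-bromo-4-(methoxymethoxy)benzene
Conditions: MOMCl, iPr2NEt, CH2Cl2, 0 → 20 °C
Reagents that add atoms: chloromethyl methyl ether (MOMCl), COCCl
Why: Routine MOM acetal formation on a phenol, giving an aryl bromide whose protecting group tolerates magnesium insertion.

Step 3
Reactants: 4 1-bromo-4-(methoxymethoxy)benzene; 2 2-hydroxy-4-methoxy-6-(methoxymethoxy)benzaldehyde
Product: 6 rac-[2-hydroxy-4-methoxy-6-(methoxymethoxy)phenyl][4-(methoxymethoxy)phenyl]methanol, via arylmagnesium bromide 5 (not isolated)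
Conditions: 4 (2.5 equiv), Mg, THF, 40 °C; then 2, THF, 0 → 20 °C; aq. NH4Cl; product carried on without chromatography
Reagents that add atoms: none
Why: Grignard formation and 1,2-addition to the aldehyde: the first equivalent of 5 only deprotonates the phenol of 2, the second adds to the carbonyl of the magnesium phenoxide, and the new carbinol centre is racemic but is erased in step 4.

Step 4
Reactants: 6 rac-[2-hydroxy-4-methoxy-6-(methoxymethoxy)phenyl][4-(methoxymethoxy)phenyl]methanol
Product: 7 5-methoxy-3-(methoxymethoxy)-2-[4-(methoxymethoxy)benzyl]phenol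
Conditions: H2 (1 atm), 10% Pd/C, EtOAc–MeOH, 20 °C
Reagents that add atoms: none
Why: Catalytic hydrogenolysis of a benzylic C–O bond, easy here because the diarylmethanol is flanked by ortho-hydroxy and ortho/para-alkoxy donors (ortho-quinone-methide-like ionisation), while aryl ethers and MOM acetals are inert to H2 on Pd/C.

Step 5
Reactants: 7 5-methoxy-3-(methoxymethoxy)-2-[4-(methoxymethoxy)benzyl]phenol
Product: 8 2-hydroxy-6-methoxy-4-(methoxymethoxy)-3-[4-(methoxymethoxy)benzyl]benzaldehyde
Conditions: MgCl2, Et3N, (CH2O)n, MeCN, 80 °C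
Reagents that add atoms: paraformaldehyde (reacts as formaldehyde), C=O
Why: Magnesium-mediated ortho-formylation of a phenol (Casnati–Skattebøl reaction): the magnesium phenoxide delivers formaldehyde only to an ortho carbon, of which a single one is free (between OH and OMe), and a second formaldehyde oxidises the hydroxymethyl group to the aldehyde by hydride transfer.

Step 6
Reactants: 9 4-hydroxybenzyl alcohol
Product: 10 [4-(methoxymethoxy)phenyl]methanol
Conditions: MOMCl (1.0 equiv), K2CO3, acetone, 0 → 20 °C
Reagents that add atoms: chloromethyl methyl ether (MOMCl), COCCl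
Why: Williamson-type MOM ether formation that is selective for the phenol, because K2CO3 deprotonates only the phenolic OH (pKa about 10) and not the benzylic alcohol.

Step 7
Reactants: 10 [4-(methoxymethoxy)phenyl]methanol
Product: 11 1-(chloromethyl)-4-(methoxymethoxy)benzene
Conditions: PPh3, N-chlorosuccinimide, THF, 0 → 20 °C
Reagents that add atoms: N-chlorosuccinimide, O=C1CCC(=O)N1Cl
Why: Appel-type chlorination of a primary benzylic alcohol through its alkoxyphosphonium salt, run under neutral conditions so that the MOM acetal never meets HCl.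

Step 8
Reactants: 8 2-hydroxy-6-methoxy-4-(methoxymethoxy)-3-[4-(methoxymethoxy)benzyl]benzaldehyde; 11 1-(chloromethyl)-4-(methoxymethoxy)benzene
Product: 12 6-methoxy-4-(methoxymethoxy)-3-[4-(methoxymethoxy)benzyl]-2-{[4-(methoxymethoxy)benzyl]oxy}benzaldehyde
Conditions: K2CO3, Bu4NI (cat.), DMF, 50 °C
Reagents that add atoms: none
Why: Williamson ether synthesis: 8 has a single phenol, acidified by the ortho aldehyde, and its potassium salt displaces chloride from the activated benzylic halide 11 under iodide catalysis, which fixes O1 and its CH2–aryl group.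

Step 9
Reactants: 12 6-methoxy-4-(methoxymethoxy)-3-[4-(methoxymethoxy)benzyl]-2-{[4-(methoxymethoxy)benzyl]oxy}benzaldehyde
Product: 13 6-methoxy-4-(methoxymethoxy)-3-[4-(methoxymethoxy)benzyl]-2-{[4-(methoxymethoxy)benzyl]oxy}benzoic acid
Conditions: NaClO2, NaH2PO4, 2-methyl-2-butene (excess), t-BuOH–THF–H2O, 0 → 20 °C
Reagents that add atoms: sodium chlorite, [Na+].[O-]Cl=O
Why: Pinnick oxidation of the aldehyde to the acid at about pH 4, tolerant of ortho-disubstituted aldehydes and of acetals, with 2-methyl-2-butene trapping HOCl before it can chlorinate the electron-rich rings.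

Step 10
Reactants: 13 6-methoxy-4-(methoxymethoxy)-3-[4-(methoxymethoxy)benzyl]-2-{[4-(methoxymethoxy)benzyl]oxy}benzoic acid
Product: 15 2-diazo-1-{6-methoxy-4-(methoxymethoxy)-3-[4-(methoxymethoxy)benzyl]-2-{[4-(methoxymethoxy)benzyl]oxy}phenyl}ethan-1-one, via acid chloride 14 (not isolated)
Conditions: 1-chloro-N,N,2-trimethylprop-1-en-1-amine, CH2Cl2, 0 → 20 °C; then CH2N2 (4 equiv), Et2O, 0 °C
Reagents that add atoms: diazomethane, C=[N+]=[N-]
Why: Acid chloride formation with an α-chloroenamine under neutral conditions (no HCl, so the MOM and para-alkoxybenzyl ethers survive), then acylation of diazomethane as in the first stage of the Arndt–Eistert sequence, a further equivalent of diazomethane consuming the HCl released.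

Step 11
Reactants: 15 2-diazo-1-{6-methoxy-4-(methoxymethoxy)-3-[4-(methoxymethoxy)benzyl]-2-{[4-(methoxymethoxy)benzyl]oxy}phenyl}ethan-1-one
Product: 16 (2S)-5-methoxy-7-(methoxymethoxy)-8-[4-(methoxymethoxy)benzyl]-2-[4-(methoxymethoxy)phenyl]chroman-4-one
Conditions: Rh2(BSP)4 (1 mol %; BSP = N-(benzenesulfonyl)prolinate, enantiomer as required for 16), CH2Cl2, slow addition of 15 at high dilution, 0 → 20 °C
Reagents that add atoms: none
Why: Rh2(BSP)4, a dimer of divalent rhodium, expels N2 from the diazoketone, and the electrophilic rhodium carbene at C3 inserts into a C–H bond of the O1–CH2–aryl methylene through a concerted, asynchronous three-centre transition state with hydride-transfer character, which forms C2–C3. The closest known reaction type is the dirhodium-carboxylate-catalysed intramolecular C–H insertion of 2-alkoxyaryl diazomethyl ketones to chroman-4-ones, including enantioselective versions with N-arylsulfonylprolinate ligands. Ring C is closed as a six-membered ring by 1,6-insertion (C3 to C2 across C4, C4a, C8a and O1), the usual 1,5-mode being unavailable because the fifth atom is O1. The one new stereocentre, C2, is set by the catalyst: the chiral prolinate pocket around the carbene distinguishes the two enantiotopic benzylic hydrogens, and the ligand enantiomer is chosen to give (2S). The step needs site selectivity for this methylene over the C5 methoxy group and over oxonium ylide formation at O1 followed by a [1,2]-benzyl (Stevens) shift; the benzylic C–H bond is activated by both O1 and the para-alkoxyaryl ring, which stabilise positive charge at C2, whereas the C5 ether offers only primary C–H bonds (the reason for a methyl and not a MOM group there). The other MOM acetals and the C8 benzyl group cannot reach the carbene, and slow addition at low concentration suppresses carbene dimerisation.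

Step 12
Reactants: 16 (2S)-5-methoxy-7-(methoxymethoxy)-8-[4-(methoxymethoxy)benzyl]-2-[4-(methoxymethoxy)phenyl]chroman-4-one
Product: 17 (2S)-5-methoxy-7-(methoxymethoxy)-8-[4-(methoxymethoxy)benzyl]-2-[4-(methoxymethoxy)phenyl]-4-[(trimethylsilyl)oxy]-2H-chromene
Conditions: TMSOTf, Et3N, CH2Cl2, −20 → 0 °C; non-aqueous work-up, used crude
Reagents that add atoms: trimethylsilyl trifluoromethanesulfonate (TMSOTf), C[Si](C)(C)OS(=O)(=O)C(F)(F)F
Why: Soft enolisation with a silyl triflate and a tertiary amine converts the ketone into its silyl enol ether without building up a free enolate, so that retro-oxa-Michael opening of ring C and loss of the C2 configuration are avoided; C2 is not touched.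

Step 13
Reactants: 17 (2S)-5-methoxy-7-(methoxymethoxy)-8-[4-(methoxymethoxy)benzyl]-2-[4-(methoxymethoxy)phenyl]-4-[(trimethylsilyl)oxy]-2H-chromene
Product: 19 (2R,3R)-3-hydroxy-5-methoxy-7-(methoxymethoxy)-8-[4-(methoxymethoxy)benzyl]-2-[4-(methoxymethoxy)phenyl]chroman-4-one, via silyloxy epoxide 18 (not isolated)
Conditions: dimethyldioxirane (1.1 equiv), acetone–CH2Cl2, −78 → −20 °C; then aq. citric acid, THF, 0 °C
Reagents that add atoms: dimethyldioxirane, CC1(C)OO1
Why: Rubottom-type oxidation: dimethyldioxirane epoxidises the electron-rich enol ether on the face opposite the C2 aryl group, and mild acid opens the silyloxy epoxide with loss of the silyl group to the α-hydroxy ketone, so the C3 hydroxyl ends up trans to the aryl group (2R,3R), which is also the more stable diequatorial arrangement.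

Step 14
Reactants: 19 (2R,3R)-3-hydroxy-5-methoxy-7-(methoxymethoxy)-8-[4-(methoxymethoxy)benzyl]-2-[4-(methoxymethoxy)phenyl]chroman-4-one
Product: 20 (2R,3R)-3,5,7-trihydroxy-8-(4-hydroxybenzyl)-2-(4-hydroxyphenyl)chroman-4-one
Conditions: BCl3 (excess), CH2Cl2, −78 → 0 °C; then MeOH; H2O
Reagents that add atoms: none
Why: Lewis acid ether cleavage: BCl3 chelated between the C4 carbonyl and the C5 oxygen removes the peri methyl group as chloromethane and also cleaves the three MOM acetals, under acidic, non-basic conditions that neither enolise C3 nor open ring C, so both stereocentres should be retained.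

**Compound list**

1 | 2,6-dihydroxy-4-methoxybenzaldehyde | COc1cc(O)c(C=O)c(O)c1 | starting material
2 | 2-hydroxy-4-methoxy-6-(methoxymethoxy)benzaldehyde | COCOc1cc(OC)cc(O)c1C=O | intermediate
3 | 4-bromophenol | Oc1ccc(Br)cc1 | starting material
4 | 1-bromo-4-(methoxymethoxy)benzene | COCOc1ccc(Br)cc1 | intermediate
5 | [4-(methoxymethoxy)phenyl]magnesium bromide (formed in the flask) | COCOc1ccc([Mg]Br)cc1 | intermediate
6 | rac-[2-hydroxy-4-methoxy-6-(methoxymethoxy)phenyl][4-(methoxymethoxy)phenyl]methanol (racemic carbinol) | COCOc1ccc(cc1)C(O)c1c(O)cc(OC)cc1OCOC | intermediate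
7 | 5-methoxy-3-(methoxymethoxy)-2-[4-(methoxymethoxy)benzyl]phenol | COCOc1ccc(Cc2c(O)cc(OC)cc2OCOC)cc1 | intermediate
8 | 2-hydroxy-6-methoxy-4-(methoxymethoxy)-3-[4-(methoxymethoxy)benzyl]benzaldehyde | O=Cc1c(OC)cc(OCOC)c(Cc2ccc(OCOC)cc2)c1O | intermediate
9 | 4-hydroxybenzyl alcohol | OCc1ccc(O)cc1 | starting material
10 | [4-(methoxymethoxy)phenyl]methanol | COCOc1ccc(CO)cc1 | intermediate
11 | 1-(chloromethyl)-4-(methoxymethoxy)benzene | COCOc1ccc(CCl)cc1 | intermediate
12 | 6-methoxy-4-(methoxymethoxy)-3-[4-(methoxymethoxy)benzyl]-2-{[4-(methoxymethoxy)benzyl]oxy}benzaldehyde | O=Cc1c(OC)cc(OCOC)c(Cc2ccc(OCOC)cc2)c1OCc1ccc(OCOC)cc1 | intermediate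
13 | 6-methoxy-4-(methoxymethoxy)-3-[4-(methoxymethoxy)benzyl]-2-{[4-(methoxymethoxy)benzyl]oxy}benzoic acid | OC(=O)c1c(OC)cc(OCOC)c(Cc2ccc(OCOC)cc2)c1OCc1ccc(OCOC)cc1 | intermediate
14 | 6-methoxy-4-(methoxymethoxy)-3-[4-(methoxymethoxy)benzyl]-2-{[4-(methoxymethoxy)benzyl]oxy}benzoyl chloride (formed in the flask) | ClC(=O)c1c(OC)cc(OCOC)c(Cc2ccc(OCOC)cc2)c1OCc1ccc(OCOC)cc1 | intermediate
15 | 2-diazo-1-{6-methoxy-4-(methoxymethoxy)-3-[4-(methoxymethoxy)benzyl]-2-{[4-(methoxymethoxy)benzyl]oxy}phenyl}ethan-1-one | [N-]=[N+]=CC(=O)c1c(OC)cc(OCOC)c(Cc2ccc(OCOC)cc2)c1OCc1ccc(OCOC)cc1 | intermediate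
16 | (2S)-5-methoxy-7-(methoxymethoxy)-8-[4-(methoxymethoxy)benzyl]-2-[4-(methoxymethoxy)phenyl]chroman-4-one | O=C1c2c(OC)cc(OCOC)c(Cc3ccc(OCOC)cc3)c2O[C@H](c2ccc(OCOC)cc2)C1 | intermediate
17 | (2S)-5-methoxy-7-(methoxymethoxy)-8-[4-(methoxymethoxy)benzyl]-2-[4-(methoxymethoxy)phenyl]-4-[(trimethylsilyl)oxy]-2H-chromene | C[Si](C)(C)OC1=C[C@@H](c2ccc(OCOC)cc2)Oc2c1c(OC)cc(OCOC)c2Cc1ccc(OCOC)cc1 | intermediate
18 | 3,4-epoxide of 17 (oxirane fused at C3–C4, its oxygen on the face opposite the C2 aryl group, trimethylsilyloxy group on C4; formed in the flask) | C[Si](C)(C)O[C@]12O[C@@H]2[C@@H](c2ccc(OCOC)cc2)Oc2c1c(OC)cc(OCOC)c2Cc1ccc(OCOC)cc1 | intermediate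
19 | (2R,3R)-3-hydroxy-5-methoxy-7-(methoxymethoxy)-8-[4-(methoxymethoxy)benzyl]-2-[4-(methoxymethoxy)phenyl]chroman-4-one (2,3-trans) | O=C1c2c(OC)cc(OCOC)c(Cc3ccc(OCOC)cc3)c2O[C@H](c2ccc(OCOC)cc2)[C@H]1O | intermediate
20 | (2R,3R)-3,5,7-trihydroxy-8-(4-hydroxybenzyl)-2-(4-hydroxyphenyl)chroman-4-one (2,3-trans) | O=C1c2c(O)cc(O)c(Cc3ccc(O)cc3)c2O[C@H](c2ccc(O)cc2)[C@H]1O | target

**Step count and risks**

Total steps: 14. Longest linear sequence: 11 steps, from 4-bromophenol 3 through steps 2, 3, 4, 5, 8, 9, 10, 11, 12, 13, 14. The chain from aldehyde 1 (steps 1, 3, 4, 5, 8, 9, 10, 11, 12, 13, 14) is equally long, and the branch from 9 (steps 6 and 7) joins at step 8.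

Steps most likely to fail:

1. Step 11. The carbene may be diverted to the O1 oxonium ylide and a [1,2]-shift of the benzyl group (contraction to a five-membered benzofuranone), or the catalyst may distinguish the two benzylic hydrogens poorly, giving low enantiomeric purity at C2. The fallback sets out from 8 and returns at 16. Addition of MeMgBr (excess, THF, 0 °C) to aldehyde 8 should give the racemic carbinol 2-(1-hydroxyethyl)-3-methoxy-5-(methoxymethoxy)-6-[4-(methoxymethoxy)benzyl]phenol F1. MnO2 in CH2Cl2 should oxidise it to the acetophenone 1-{2-hydroxy-6-methoxy-4-(methoxymethoxy)-3-[4-(methoxymethoxy)benzyl]phenyl}ethan-1-one F2. Condensation with N,N-dimethylformamide dimethyl acetal should give the enaminone (E)-3-(dimethylamino)-1-{2-hydroxy-6-methoxy-4-(methoxymethoxy)-3-[4-(methoxymethoxy)benzyl]phenyl}prop-2-en-1-one F3. Warm dilute acetic acid should close F3 to the chromone 5-methoxy-7-(methoxymethoxy)-8-[4-(methoxymethoxy)benzyl]-4H-chromen-4-one F4. Asymmetric conjugate addition of 4-(methoxymethoxy)phenylboronic acid to F4 under divalent palladium catalysis (Pd(OCOCF3)2, 4-tert-butyl-2-(pyridin-2-yl)-4,5-dihydrooxazole, NH4PF6, H2O, 1,2-dichloroethane, 60 °C) should then deliver flavanone 16, the ligand enantiomer being chosen for (2S).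

2. Step 12. The silyl triflate may strip or exchange the MOM acetals, and the moisture-sensitive trimethylsilyl enol ether may revert to the ketone before it is oxidised. The fallback sets out from 16 and returns at 19. The ketone is deprotonated with KN(SiMe3)2 in THF at −78 °C and the cold enolate is oxidised directly with 2-(phenylsulfonyl)-3-phenyloxaziridine (Davis oxidation), then quenched at −78 °C with aq. NH4Cl. Keeping the enolate at low temperature should limit expulsion of the O1 phenoxide from it. The reagent should again approach anti to the C2 aryl group and give the trans hydroxy ketone 19 without Lewis acid and without an isolated enol ether. Steps 12 and 13 are replaced by this one operation.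

3. Step 14. Chloromethyl methyl ether released from the acetals in the presence of BCl3 may alkylate the electron-rich ring A at C6 or bridge neighbouring oxygens, and prolonged Lewis acid contact may ionise the benzylic C2–O1 bond and epimerise C2. The fallback sets out from 19 and returns at 20. The three MOM acetals are first exchanged off with HCl in MeOH at 40 °C, which should give (2R,3R)-3,7-dihydroxy-8-(4-hydroxybenzyl)-2-(4-hydroxyphenyl)-5-methoxychroman-4-one F5 with only dimethoxymethane as co-product. BCl3 at −78 → 0 °C then has just the chelated C5 methyl ether to cleave and should give 20.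

**Further compounds**

F1 | step 11 | 2-(1-hydroxyethyl)-3-methoxy-5-(methoxymethoxy)-6-[4-(methoxymethoxy)benzyl]phenol (racemic) | CC(O)c1c(OC)cc(OCOC)c(Cc2ccc(OCOC)cc2)c1O
F2 | step 11 | 1-{2-hydroxy-6-methoxy-4-(methoxymethoxy)-3-[4-(methoxymethoxy)benzyl]phenyl}ethan-1-one | CC(=O)c1c(OC)cc(OCOC)c(Cc2ccc(OCOC)cc2)c1O
F3 | step 11 | (E)-3-(dimethylamino)-1-{2-hydroxy-6-methoxy-4-(methoxymethoxy)-3-[4-(methoxymethoxy)benzyl]phenyl}prop-2-en-1-one | CN(C)/C=C/C(=O)c1c(OC)cc(OCOC)c(Cc2ccc(OCOC)cc2)c1O
F4 | step 11 | 5-methoxy-7-(methoxymethoxy)-8-[4-(methoxymethoxy)benzyl]-4H-chromen-4-one | O=c1ccoc2c(Cc3ccc(OCOC)cc3)c(OCOC)cc(OC)c12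
F0 | step 12 | none | none
F5 | step 14 | (2R,3R)-3,7-dihydroxy-8-(4-hydroxybenzyl)-2-(4-hydroxyphenyl)-5-methoxychroman-4-one | O=C1c2c(OC)cc(O)c(Cc3ccc(O)cc3)c2O[C@H](c2ccc(O)cc2)[C@H]1O
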